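Readings and results are simulated with made-up constants, noise included.

Molar per minute is the unit to read this flask in.

- Sunday's: starting material 0.80 M; reagent 0.80 M; free catalyst 4 mM; the very flask that is asked about, followed so far
- flask: starting material 0.80 M; reagent 0.800 M; free catalyst 4.0 mM; time 20 min

Sunday's run (percent of the starting material charged)

| time / min | starting material / % | product / % |
|---|---|---|
| 0.667 | 97.6 | 2.3 |
| 1.33 | 95.0 | 4.5 |
| 3.00 | 89.3 | 10.9 |
| 8.00 | 71.7 | 28.0 |

(scatter of a reading: 0.5 percentage points)

- the numbers in the tables scatter with a standard deviation of 0.5 percentage points

- concentration of starting material at 20 min, in M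
- concentration of product at 20 min, in M

What do you take from Sunday's run? The steady draw, meaning the product made per minute, reckoned from the last reading: 0.0280 M/min.

Does it hold along the run? At 3.00 min the same sum gives 0.0291 M/min, so I see no clear change.

Couldn't a slowdown hide in the scatter? A flask slowing in step with [starting material] from that draw would hold 75.6 % at 8.00 min. Sunday's run read 71.7 %, which is lower, and a reading scatters by 0.5 points.

Your answer for 20 min? My own reckoning is 0.560 M of product, leaving 0.240 M of starting material. At this draw the charge lasts 28.6 min, longer than the time asked.

But your last reading stands at 8.00 min. What then? That is the risk: I have no reading of [starting material] below 71.7 %, and I commit to the draw anyway.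

The forecast reads the run as “a saturated catalyst, near zero-order” and gives 0.25 M of starting material and 0.55 M of product, which differ from my figures.

The flask at 20 min holds 0.246 M of starting material and 0.550 M of product.

    free catalyst + by-product ⇌ idle complex, settled at all times (K = 1.70 /M)
    catalyst intermediate C ⇌ catalyst intermediate D (K = 0.480, k = 0.820 /s)
    catalyst intermediate D → free catalyst + product (k = 0.480 /s)
    reagent + catalyst intermediate A → catalyst intermediate B (k = 12.0 /M/s)
    catalyst intermediate B → by-product + catalyst intermediate C (k = 1.20 /s)
    starting material + free catalyst → catalyst intermediate A (k = 53.0 /M/s)

In this flask catalyst intermediate C holds 64.5 % of the catalyst at 2.00 min and 62.0 % at 20.0 min. The draw goes once more to the flask charged with 0.48 M of reagent, which is the limiting reagent there. The draw asks for 0.560 M by 20 min, more than that charge, and at this draw the reagent lasts 17.1 min. That flask gives 0.480 M of product, with 0.0207 % of its reagent left.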